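**Plan**

1. Ring A is the arene, ring B the dihydrofuran (O1, C2, C3), ring C the cyclohexane (C1'–C6', C1' bonded to C2). On ring C the oxygens on C1' and C3' are 1,3-cis and the C4' methoxy group is trans to the C3' oxygen, so an Si–H unit carried by the C1' oxygen can add across a C3'=C4' methyl enol ether from one face.
2. Retrosynthetic cuts: C3'–O (from C3'–Si) and the O–Si tether; C3'=C4' (ring-closing metathesis); C1'–C2' (allyl addition to a C1' ketone); C5'–C6' (enolate alkylation); C1'–C6' (Weinreb ketone synthesis); O1–C2 and C2–C3 ((4+1) annulation of an ortho-quinone methide); C3–C3a (ortho-hydroxyalkylation of the phenol).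
3. Forward order: ring A receives its side chains, ring B closes by the (4+1) annulation, the C2 acyl chain is built out, ring C closes by metathesis, a temporary oxasilolane ring forms and is opened oxidatively.
4. Stereochemistry: C3 and C2 (trans) come from a cinchona-derived ammonium ylide; C1' from chelate-controlled allylation; C3' and C4' from the tethered syn hydrosilylation, kept by a stereoretentive Tamao–Fleming oxidation.

Key step: step 12

Conventions: TBS = tert-butyldimethylsilyl; Bf = (2S,3R)-3-(TBSO-methyl)-7-methoxy-5-(3-TBSO-propyl)-2,3-dihydro-1-benzofuran-2-yl.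
The ammonium ylide is derived from quinidine or quinine, whichever gives the (2S,3R) ring B amide in step 5; the two pseudoenantiomeric salts are made the same way, and a trial settles the choice.

**Route**

Step 1
Reactants: 1 dihydroconiferyl alcohol
Product: 2 4-[3-(TBSO)propyl]-2-methoxyphenol
Conditions: TBSCl (1.05 equiv), imidazole, CH2Cl2, 0 °C
Reagents that add atoms: tert-butyldimethylsilyl chloride, CC(C)(C)[Si](C)(C)Cl
Why: Chemoselective silyl ether formation, in which the unhindered primary alkanol should react ahead of the hydrogen-bonded, ortho-substituted phenol when one equivalent of chloride is used at 0 °C.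

Step 2
Reactants: 2 4-[3-(TBSO)propyl]-2-methoxyphenol; 3 (tert-butyldimethylsilyloxy)acetaldehyde
Product: 5 2-[2-(TBSO)-1-hydroxyethyl]-6-methoxy-4-[3-(TBSO)propyl]phenol (racemic), via bromomagnesium phenolate 4 (not isolated)
Conditions: EtMgBr (1.0 equiv), Et2O, 0 °C; solvent exchange to CH2Cl2; 3 (1.2 equiv), rt; pH 7 buffer
Reagents that add atoms: none
Why: Ortho-selective hydroxyalkylation of a magnesium phenolate, in which the metal-bound aldehyde should be delivered through a six-membered chelate to the only free ortho carbon; the new carbinol centre is racemic and disappears in step 5.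

Step 3
Reactants: 6 quinidine or quinine
Product: 7 9-O-methylquinidine or 9-O-methylquinine
Conditions: NaH, DMF, 0 °C; MeI (1.05 equiv), 0 °C to rt
Reagents that add atoms: iodomethane, CI
Why: Williamson ether synthesis, in which the sodium alkoxide of the C9 hydroxyl should outcompete both tertiary nitrogens for one equivalent of iodomethane at low temperature.

Step 4
Reactants: 7 9-O-methylquinidine or 9-O-methylquinine; 8 2-bromo-N-methoxy-N-methylacetamide
Product: 9 N-{2-[methoxy(methyl)amino]-2-oxoethyl}-9-O-methylquinidinium or -quininium bromide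
Conditions: THF, rt; the salt is collected by filtration
Reagents that add atoms: none
Why: Menshutkin quaternisation, in which the quinuclidine nitrogen, far more nucleophilic than the quinoline nitrogen, should be alkylated by the activated α-bromoamide.

Step 5
Reactants: 5 2-[2-(TBSO)-1-hydroxyethyl]-6-methoxy-4-[3-(TBSO)propyl]phenol; 9 N-{2-[methoxy(methyl)amino]-2-oxoethyl}-9-O-methylquinidinium or -quininium bromide (pseudoenantiomer as required for 13)
Product: 13 (2S,3R)-3-(TBSO-methyl)-N,7-dimethoxy-N-methyl-5-(3-TBSO-propyl)-2,3-dihydro-1-benzofuran-2-carboxamide, via ortho-quinone methide 10 (not isolated), via benzylic sulfone 11 (not isolated), via ammonium ylide 12 (not isolated)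
Conditions: p-TolSO2H (1.2 equiv), 4 Å molecular sieves, CH2Cl2, rt; then 9 (1.2 equiv), Cs2CO3 (5 equiv), rt; 7 is recovered by acid extraction
Reagents that add atoms: none
Why: One-pot sequence ending in the formal (4+1) annulation of an ammonium ylide with an ortho-quinone methide, in which the sulfinic acid (anhydrous and weakly acidic, so the silyl ethers are spared) dehydrates 5 and stores the quinone methide 10 as its conjugate-addition sulfone 11, Cs2CO3 then releases 10 from this reservoir at low concentration and 12 from 9, conjugate addition of 12 sets C3 under control of the chiral ammonium group, and anti displacement of the amine by the phenoxide at C2 should close ring B as the 2,3-trans (2S,3R) isomer.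

Step 6
Reactants: 13 (2S,3R)-3-(TBSO-methyl)-N,7-dimethoxy-N-methyl-5-(3-TBSO-propyl)-2,3-dihydro-1-benzofuran-2-carboxamide
Product: 14 1-Bf-ethan-1-one
Conditions: MeMgBr (1.5 equiv), THF, −78 to 0 °C; pH 7 buffer
Reagents that add atoms: methylmagnesium bromide, C[Mg]Br
Why: Weinreb ketone synthesis, in which the N-methoxy-N-methylamide should accept a single methyl group and both ring B stereocentres stay untouched.

Step 7
Reactants: 15 2-methoxypropene
Product: 16 3-bromo-2-methoxyprop-1-ene
Conditions: N-bromosuccinimide, PhCF3, 0 °C to rt; filtration, distillation from K2CO3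
Reagents that add atoms: N-bromosuccinimide, O=C1CCC(=O)N1Br
Why: Electrophilic bromination of the enol ether followed by loss of a methyl proton (deconjugative allylic bromination) should give the known 2-methoxyallyl bromide, an acetonyl cation equivalent.

Step 8
Reactants: 14 1-Bf-ethan-1-one; 16 3-bromo-2-methoxyprop-1-ene
Product: 18 1-Bf-4-methoxypent-4-en-1-one, via lithium enolate 17 (not isolated)
Conditions: LiN(i-Pr)2 (1.05 equiv), THF, −78 °C; 16 (1.5 equiv), DMPU, −78 to −30 °C; pH 7 buffer
Reagents that add atoms: none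
Why: Kinetic enolate alkylation, in which the amide base should remove a methyl proton in preference to the hindered C2–H and the allylic bromide then forms the C5'–C6' bond, neutral work-up preserving the enol ether.

Step 9
Reactants: 18 1-Bf-4-methoxypent-4-en-1-one
Product: 19 (4S)-4-Bf-7-methoxyocta-1,7-dien-4-ol
Conditions: CH2=CHCH2MgBr (1.0 M in Et2O, 1.5 equiv) added to 18 in CH2Cl2, −78 °C; pH 7 buffer
Reagents that add atoms: allylmagnesium bromide, C=CC[Mg]Br
Why: Grignard allylation under Cram-chelate control, in which the weakly coordinating solvent should let magnesium bind the ketone oxygen and O1 before C–C bond formation, so that allyl adds to the C1' face anti to C3 and sets (S)-C1'.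

Step 10
Reactants: 19 (4S)-4-Bf-7-methoxyocta-1,7-dien-4-ol
Product: 20 (1S)-1-Bf-4-methoxycyclohex-3-en-1-ol
Conditions: second-generation Grubbs catalyst RuCl2(=CHPh)(PCy3)(H2IMes) (5 mol %), toluene (0.005 M), 60 °C; chromatography on Et3N-treated silica
Reagents that add atoms: none
Why: Ring-closing metathesis of a terminal alkene with a 1,1-disubstituted enol ether, in which the catalyst should load on the allyl terminus and close ring C onto the methoxyalkene with loss of ethene, placing the C3'=C4' enol ether homoallylic to the untouched C1' carbinol.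

Step 11
Reactants: 20 (1S)-1-Bf-4-methoxycyclohex-3-en-1-ol; 21 chlorodimethylsilane
Product: 22 [(1S)-1-Bf-4-methoxycyclohex-3-en-1-yl]oxy(dimethyl)silane
Conditions: 21 (1.5 equiv), Et3N (3 equiv), DMAP (0.1 equiv), CH2Cl2, 0 °C to rt; filtration through basic alumina
Reagents that add atoms: none
Why: O-silylation of the tertiary alcohol by the small chlorosilane under nucleophilic catalysis should install the Si–H tether, the excess amine keeping HCl away from the enol ether.

Step 12
Reactants: 22 [(1S)-1-Bf-4-methoxycyclohex-3-en-1-yl]oxy(dimethyl)silane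
Product: 23 (1S,2S,5S)-5-Bf-2-methoxy-7,7-dimethyl-6-oxa-7-silabicyclo[3.2.1]octane
Conditions: Pt2[(CH2=CHSiMe2)2O]3 (1 mol % zerovalent platinum), toluene, 25 to 50 °C
Reagents that add atoms: none
Why: The Si–H bond should add oxidatively to zerovalent platinum, the C3'=C4' bond then inserts in syn fashion and reductive elimination closes a Chalk–Harrod cycle with silicon on C3' and hydrogen on C4'. The nearest known reaction type is the platinum-catalysed intramolecular hydrosilylation of homoallylic and enol-ether-bearing alcohols through their dimethylsilyl ethers. The oxasilolane ring (O–Si–C3'–C2'–C1') closes in the 5-exo mode and forms a 6-oxa-7-silabicyclo[3.2.1]octane together with ring C. C3' is controlled by the tether, which reaches the alkene only on the face of the C1' oxygen, and C4' by the syn course of the addition, which puts hydrogen on that same face and so leaves the methoxy group trans to silicon. Three selectivities are required (face, regiochemistry, syn addition): the short tether fixes the face and the five-membered ring, silicon prefers the less substituted β-carbon of the enol ether over the fully substituted C4', and the bulky C1' substituent stays equatorial so that the O–SiHMe2 arm is axial and near C3'. The neutral, chloride-free catalyst also spares the acid-labile enol ether.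

Step 13
Reactants: 23 (1S,2S,5S)-5-Bf-2-methoxy-7,7-dimethyl-6-oxa-7-silabicyclo[3.2.1]octane
Product: 24 (1S,3S,4S)-1-Bf-4-methoxycyclohexane-1,3-diol
Conditions: 30% aq H2O2, KF, KHCO3, THF/MeOH (1:1), rt
Reagents that add atoms: hydrogen peroxide, OO
Why: Tamao–Fleming oxidation, in which fluoride-assisted peroxide attack on silicon and migration of C3' from silicon to oxygen with retention should give the C3' alcohol cis to the freed C1' hydroxyl, the buffered medium keeping the β-methoxy silane from eliminating.

Step 14
Reactants: 24 (1S,3S,4S)-1-Bf-4-methoxycyclohexane-1,3-diol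
Product: 25 target
Conditions: Bu4NF (3 equiv), THF, 0 °C to rt
Reagents that add atoms: none
Why: Fluoride desilylation of the two primary silyl ethers should free the hydroxymethyl and hydroxypropyl groups without touching any stereocentre.

**Compound list**

1 | dihydroconiferyl alcohol, 4-(3-hydroxypropyl)-2-methoxyphenol | COc1cc(CCCO)ccc1O | starting material
2 | 4-[3-(tert-butyldimethylsilyloxy)propyl]-2-methoxyphenol | COc1cc(CCCO[Si](C)(C)C(C)(C)C)ccc1O | intermediate
3 | (tert-butyldimethylsilyloxy)acetaldehyde | O=CCO[Si](C)(C)C(C)(C)C | starting material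
4 | bromomagnesium 4-[3-(tert-butyldimethylsilyloxy)propyl]-2-methoxyphenolate (formed in the flask) | COc1cc(CCCO[Si](C)(C)C(C)(C)C)ccc1O[Mg]Br | intermediate
5 | 2-[2-(tert-butyldimethylsilyloxy)-1-hydroxyethyl]-6-methoxy-4-[3-(tert-butyldimethylsilyloxy)propyl]phenol, racemic at the carbinol carbon | COc1cc(CCCO[Si](C)(C)C(C)(C)C)cc(C(O)CO[Si](C)(C)C(C)(C)C)c1O | intermediate
6 | quinidine or quinine (alkaloid stereochemistry not shown in 6, 7, 9 and 12) | COc1ccc2nccc(C(O)C3CC4CCN3CC4C=C)c2c1 | starting material
7 | 9-O-methylquinidine or 9-O-methylquinine | COc1ccc2nccc(C(OC)C3CC4CCN3CC4C=C)c2c1 | intermediate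
8 | 2-bromo-N-methoxy-N-methylacetamide | CON(C)C(=O)CBr | starting material
9 | N-{2-[methoxy(methyl)amino]-2-oxoethyl}-9-O-methylquinidinium or -quininium bromide (quinuclidine nitrogen alkylated) | COc1ccc2nccc(C(OC)C3CC4CC[N+]3(CC(=O)N(C)OC)CC4C=C)c2c1.[Br-] | intermediate
10 | (6E)-6-[2-(tert-butyldimethylsilyloxy)ethylidene]-2-methoxy-4-[3-(tert-butyldimethylsilyloxy)propyl]cyclohexa-2,4-dien-1-one, the ortho-quinone methide (formed in the flask) | CC(C)(C)[Si](C)(C)OC/C=C1\C=C(CCCO[Si](C)(C)C(C)(C)C)C=C(OC)C1=O | intermediate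
11 | 2-[2-(tert-butyldimethylsilyloxy)-1-(4-methylphenylsulfonyl)ethyl]-6-methoxy-4-[3-(tert-butyldimethylsilyloxy)propyl]phenol, racemic at the sulfonyl-bearing carbon (formed in the flask) | COc1cc(CCCO[Si](C)(C)C(C)(C)C)cc(C(CO[Si](C)(C)C(C)(C)C)S(=O)(=O)c2ccc(C)cc2)c1O | intermediate
12 | ammonium ylide of 9 (formed in the flask) | COc1ccc2nccc(C(OC)C3CC4CC[N+]3([CH-]C(=O)N(C)OC)CC4C=C)c2c1 | intermediate
13 | (2S,3R)-3-[(tert-butyldimethylsilyloxy)methyl]-N,7-dimethoxy-N-methyl-5-[3-(tert-butyldimethylsilyloxy)propyl]-2,3-dihydro-1-benzofuran-2-carboxamide (2,3-trans) | COc1cc(CCCO[Si](C)(C)C(C)(C)C)cc2c1O[C@H](C(=O)N(C)OC)[C@H]2CO[Si](C)(C)C(C)(C)C | intermediate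
14 | 1-Bf-ethan-1-one, the trans-2-acetyl dihydrobenzofuran | COc1cc(CCCO[Si](C)(C)C(C)(C)C)cc2c1O[C@H](C(C)=O)[C@H]2CO[Si](C)(C)C(C)(C)C | intermediate
15 | 2-methoxypropene | COC(C)=C | starting material
16 | 3-bromo-2-methoxyprop-1-ene (2-methoxyallyl bromide) | COC(=C)CBr | intermediate
17 | lithium enolate of 14 on the methyl side (formed in the flask) | COc1cc(CCCO[Si](C)(C)C(C)(C)C)cc2c1O[C@H](C(=C)O[Li])[C@H]2CO[Si](C)(C)C(C)(C)C | intermediate
18 | 1-Bf-4-methoxypent-4-en-1-one | COc1cc(CCCO[Si](C)(C)C(C)(C)C)cc2c1O[C@H](C(=O)CCC(OC)=C)[C@H]2CO[Si](C)(C)C(C)(C)C | intermediate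
19 | (4S)-4-Bf-7-methoxyocta-1,7-dien-4-ol | COc1cc(CCCO[Si](C)(C)C(C)(C)C)cc2c1O[C@H]([C@](CC=C)(O)CCC(OC)=C)[C@H]2CO[Si](C)(C)C(C)(C)C | intermediate
20 | (1S)-1-Bf-4-methoxycyclohex-3-en-1-ol | COc1cc(CCCO[Si](C)(C)C(C)(C)C)cc2c1O[C@H]([C@]3(O)CCC(OC)=CC3)[C@H]2CO[Si](C)(C)C(C)(C)C | intermediate
21 | chlorodimethylsilane | C[SiH](C)Cl | starting material
22 | [(1S)-1-Bf-4-methoxycyclohex-3-en-1-yl]oxy(dimethyl)silane, the dimethylsilyl ether of 20 | COc1cc(CCCO[Si](C)(C)C(C)(C)C)cc2c1O[C@H]([C@]3(O[SiH](C)C)CCC(OC)=CC3)[C@H]2CO[Si](C)(C)C(C)(C)C | intermediate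
23 | (1S,2S,5S)-5-Bf-2-methoxy-7,7-dimethyl-6-oxa-7-silabicyclo[3.2.1]octane (silicon on C3' cis to the C1' oxygen, methoxy on C4' trans to silicon) | COc1cc(CCCO[Si](C)(C)C(C)(C)C)cc2c1O[C@H]([C@]3(O4)CC[C@H](OC)[C@@H]([Si]4(C)C)C3)[C@H]2CO[Si](C)(C)C(C)(C)C | intermediate
24 | (1S,3S,4S)-1-Bf-4-methoxycyclohexane-1,3-diol | COc1cc(CCCO[Si](C)(C)C(C)(C)C)cc2c1O[C@H]([C@]1(O)CC[C@H](OC)[C@@H](O)C1)[C@H]2CO[Si](C)(C)C(C)(C)C | intermediate
25 | (1S,3S,4S)-1-[(2S,3R)-3-(hydroxymethyl)-5-(3-hydroxypropyl)-7-methoxy-2,3-dihydro-1-benzofuran-2-yl]-4-methoxycyclohexane-1,3-diol | COc1cc(CCCO)cc2c1O[C@H]([C@]1(O)CC[C@H](OC)[C@@H](O)C1)[C@H]2CO | target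

**Totals**

Total step count: 14. Longest linear sequence: 11 steps (1, 2, 5, 6, 8, 9, 10, 11, 12, 13, 14, starting from compound 1).

**Steps most likely to fail, with fallbacks**

1. Step 5. The chiral ammonium ylide may not discriminate the two faces of 10 well enough, giving ring B in low enantiomeric purity, and a 1,5-hydrogen shift of the alkyl-substituted quinone methide may compete with the addition.
   Fallback, setting out from 5 and returning at 13: stereodifferentiation is moved to a covalently bound auxiliary with separation of diastereomers. (−)-Menthol is acylated with bromoacetyl bromide (pyridine, CH2Cl2, 0 °C) to (1R,2S,5R)-menthyl bromoacetate F1, and dimethyl sulfide in acetone converts this into the sulfonium bromide F2. Diol 5 is taken to sulfone 11 with p-TolSO2H as in the first stage of step 5. With Cs2CO3 in CH2Cl2 the ester-stabilised sulfonium ylide from F2, a stronger nucleophile, should capture 10 (released from 11) in the established sulfur-ylide (4+1) annulation and give the trans esters as two diastereomers. The (2S,3R) member, menthyl ester F3, is separated by chromatography or crystallisation, and Me(MeO)NH·HCl with i-PrMgCl (THF, −20 °C) turns it into 13.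

2. Step 9. Carbon–carbon bond formation by the very reactive allyl reagent may outrun chelate formation, which would erode or reverse facial selectivity at C1'.
   Fallback, setting out from 18 and returning at 19: the allyl group is introduced in masked form by an ordinary alkyl Grignard reagent, which adds through the magnesium chelate. PhS(CH2)3MgBr (THF/Et2O, −78 °C) should give the sulfide carbinol F4 with the same C1' configuration. Buffered NaIO4 in aqueous MeOH oxidises it to the sulfoxide F5, and thermal syn-elimination (toluene, 110 °C, CaCO3 and P(OMe)3 as sulfenic acid traps) unveils the terminal alkene of 19.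

3. Step 12. Reversible platinum hydride insertion may move the enol ether double bond to C4'=C5' before the C–Si bond forms, which would carry silicon to C5', or closure of the bridged ring may be too slow.
   Fallback, setting out from 13 and returning at 24: the tethered hydrosilylation is replaced by hydroxyl-directed epoxidation and trans-diaxial methanolysis of a plain cyclohexene. CH2=CH(CH2)2MgBr converts 13 into the pentenyl ketone F6. Chelation-controlled Sakurai allylation (allylSiMe3, TiCl4, CH2Cl2, −78 °C, possible here because no enol ether is present) gives the diene carbinol F7 with C1' as in 19. Ring-closing metathesis with the catalyst of step 10 gives the cyclohexenol F8. VO(acac)2 and t-BuOOH deliver oxygen syn to the tertiary hydroxyl and give the cis-epoxy alcohol F9. NaOMe in MeOH at reflux should open it at C4' in the trans-diaxial sense, because the large C1' substituent holds the ring with that substituent equatorial, and this gives 24.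

**Further compounds**

F1 | step 5 | (1R,2S,5R)-menthyl bromoacetate | CC(C)[C@@H]1CC[C@@H](C)C[C@H]1OC(=O)CBr
F2 | step 5 | dimethyl{2-[(1R,2S,5R)-menthyloxy]-2-oxoethyl}sulfonium bromide | CC(C)[C@@H]1CC[C@@H](C)C[C@H]1OC(=O)C[S+](C)C.[Br-]
F3 | step 5 | (1R,2S,5R)-menthyl (2S,3R)-3-[(tert-butyldimethylsilyloxy)methyl]-7-methoxy-5-[3-(tert-butyldimethylsilyloxy)propyl]-2,3-dihydro-1-benzofuran-2-carboxylate | COc1cc(CCCO[Si](C)(C)C(C)(C)C)cc2c1O[C@H](C(=O)O[C@@H]3C[C@H](C)CC[C@H]3C(C)C)[C@H]2CO[Si](C)(C)C(C)(C)C
F4 | step 9 | (4S)-4-Bf-7-methoxy-1-(phenylsulfanyl)oct-7-en-4-ol | COc1cc(CCCO[Si](C)(C)C(C)(C)C)cc2c1O[C@H]([C@](CCCSc3ccccc3)(O)CCC(OC)=C)[C@H]2CO[Si](C)(C)C(C)(C)C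
F5 | step 9 | (4S)-4-Bf-7-methoxy-1-(phenylsulfinyl)oct-7-en-4-ol, mixture at sulfur | COc1cc(CCCO[Si](C)(C)C(C)(C)C)cc2c1O[C@H]([C@](CCCS(=O)c3ccccc3)(O)CCC(OC)=C)[C@H]2CO[Si](C)(C)C(C)(C)C
F6 | step 12 | 1-Bf-pent-4-en-1-one | COc1cc(CCCO[Si](C)(C)C(C)(C)C)cc2c1O[C@H](C(=O)CCC=C)[C@H]2CO[Si](C)(C)C(C)(C)C
F7 | step 12 | (4S)-4-Bf-octa-1,7-dien-4-ol | COc1cc(CCCO[Si](C)(C)C(C)(C)C)cc2c1O[C@H]([C@](CC=C)(O)CCC=C)[C@H]2CO[Si](C)(C)C(C)(C)C
F8 | step 12 | (1S)-1-Bf-cyclohex-3-en-1-ol | COc1cc(CCCO[Si](C)(C)C(C)(C)C)cc2c1O[C@H]([C@]3(O)CCC=CC3)[C@H]2CO[Si](C)(C)C(C)(C)C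
F9 | step 12 | (1S,3S,4R)-1-Bf-3,4-epoxycyclohexan-1-ol, epoxide oxygen cis to the hydroxyl | COc1cc(CCCO[Si](C)(C)C(C)(C)C)cc2c1O[C@H]([C@]3(O)CC[C@H]4O[C@H]4C3)[C@H]2CO[Si](C)(C)C(C)(C)C
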